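**Retrosynthetic overview** (oxane numbering: O1, C2 = CMe2, C3 = CHBr, C6 = C(CH3)(cyclohexyl))

1. The ring halogens go on last: the tertiary C–Br is cut back to a trans-diaxial chlorohydrin, and this to the ring alkene of a limonene-derived bromo-oxane.
2. The oxane is opened by cutting its C2–C3 bond and its O1–C6 bond together, which leaves acetone and a C12 chain that is an α-bromo carbanion at one end and a 1,1-disubstituted alkene (masked tertiary cation) at the other.
3. The feature that allows this: O1 sits between two fully substituted carbons, C2 (gem-dimethyl, the carbonyl carbon of acetone) and C6 (methyl and cyclohexenyl, the Markovnikov carbon of an isopropenyl-type alkene), and C3 carries bromine β to O1 (bromohydrin retron). The step is a formal oxa-[4+2] union of acetone with a 1,4-dipole.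
4. The α-bromo carbanion is a configurationally defined magnesium carbenoid from an α-bromo sulfoxide; the chain comes from (R)-limonene by allylic lithiation/ethylene oxide, Appel bromination and Andersen sulfoxide synthesis.
5. Stereochemistry and ring order: the cyclohexene ring and its C1 are bought (limonene); the sulfur stereocentre is bought (sulfinate) and relayed to oxane C3 and then C6 as the oxane closes in the key step; cyclohexane C3 and C4 are relayed from C1.

Key step: step 5

Assumption: the α-bromination in step 4 is taken to proceed without change of the arrangement at sulfur; whichever sulfinate enantiomer delivers the (S)-configured C–Br carbon is used in step 3, since only this carbon configuration is carried into step 5.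

**Step 1**
Reactants: 1 (R)-(+)-limonene; 2 ethylene oxide
Product: 4 4-[(1R)-4-methylcyclohex-3-en-1-yl]pent-4-en-1-ol, via allyllithium 3 (not isolated)
Conditions: n-BuLi, TMEDA, hexane, 25 °C; then 2, THF, −78 to 0 °C
Reagents that add atoms: none
Why: Allylic lithiation of the isopropenyl methyl group by n-BuLi·TMEDA should give a symmetrical 2-substituted allyllithium that opens ethylene oxide by SN2 attack (epoxide alkylation), the ring stereocentre not being involved.

**Step 2**
Reactants: 4 4-[(1R)-4-methylcyclohex-3-en-1-yl]pent-4-en-1-ol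
Product: 5 (4R)-4-(5-bromopent-1-en-2-yl)-1-methylcyclohex-1-ene
Conditions: CBr4, PPh3, CH2Cl2, 0 °C
Reagents that add atoms: carbon tetrabromide, BrC(Br)(Br)Br
Why: Appel reaction, in which the oxyphosphonium ion of the primary alcohol is displaced by bromide (SN2) and the two alkenes should stay untouched.

**Step 3**
Reactants: 5 (4R)-4-(5-bromopent-1-en-2-yl)-1-methylcyclohex-1-ene; 6 menthyl 4-methylbenzenesulfinate, its enantiomer chosen for the (S) C–Br carbon of 9
Product: 8 1-methyl-4-({4-[(1R)-4-methylcyclohex-3-en-1-yl]pent-4-en-1-yl}sulfinyl)benzene, via Grignard reagent 7 (not isolated)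
Conditions: Mg, THF, 40 °C; then 6, THF, −40 to 0 °C
Reagents that add atoms: none
Why: Andersen sulfoxide synthesis, in which the Grignard reagent displaces mentholate at sulfur with inversion, so that the sulfur stereocentre of 8 is bought with sulfinate 6.

**Step 4**
Reactants: 8 1-methyl-4-({4-[(1R)-4-methylcyclohex-3-en-1-yl]pent-4-en-1-yl}sulfinyl)benzene
Product: 9 1-({(1S)-1-bromo-4-[(1R)-4-methylcyclohex-3-en-1-yl]pent-4-en-1-yl}sulfinyl)-4-methylbenzene
Conditions: NBS, K2CO3, CH2Cl2, 0 °C, dark
Reagents that add atoms: N-bromosuccinimide, O=C1CCC(=O)N1Br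
Why: α-Halogenation of a sulfoxide through the S-bromosulfoxonium ion and its ylide, in which the sulfur stereocentre should control the new C–Br stereocentre (1,2-asymmetric induction), any minor epimer being removed by chromatography.

**Step 5**
Reactants: 9 1-({(1S)-1-bromo-4-[(1R)-4-methylcyclohex-3-en-1-yl]pent-4-en-1-yl}sulfinyl)-4-methylbenzene; 10 acetone
Product: 13 (3S,6R)-3-bromo-2,2,6-trimethyl-6-[(1R)-4-methylcyclohex-3-en-1-yl]oxane, via magnesium carbenoid 11 (not isolated), via bromohydrin 12 (not isolated)
Conditions: EtMgCl, THF/toluene, −78 °C; then 10, −78 °C; then MsOH, CH2Cl2, −40 to 0 °C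
Reagents that add atoms: none
Why: Sulfoxide–magnesium exchange (inversion at sulfur, retention at carbon) should turn 9 into the α-bromoalkyl magnesium carbenoid 11, which adds to acetone with retention to give the magnesium alkoxide of bromohydrin 12, whose covalent Mg–O bond suppresses epoxide closure at −78 °C; methanesulfonic acid then protonates the 1,1-disubstituted alkene in the Markovnikov sense and the tertiary hydroxyl captures the tertiary cation. The closest known reaction types are the 1,2-addition of α-haloalkyl magnesium and lithium carbenoids to carbonyl compounds and the Brønsted-acid hydroalkoxylation of δ-hydroxy 1,1-disubstituted alkenes to 2,2,6,6-tetrasubstituted oxanes. The oxane ring closes by 6-exo-trig attack of oxygen on C6. C3 is controlled by the carbenoid carbon (reagent control, relayed from the bought sulfur stereocentre); C6 is controlled by a chair transition state with bromine equatorial and antiperiplanar to the ring C–O bond and the cyclohexenyl group equatorial (1,4-relay from C3), which is the least secure selectivity of the route. The step needs a carbenoid that neither loses its configuration nor undergoes α-elimination before it meets acetone, which magnesium as counter-ion and −78 °C should secure, and chemoselective protonation of the 1,1-disubstituted alkene over the ring alkene, which fast intramolecular capture by the hydroxyl and the low temperature should secure.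

**Step 6**
Reactants: 13 (3S,6R)-3-bromo-2,2,6-trimethyl-6-[(1R)-4-methylcyclohex-3-en-1-yl]oxane
Product: 14 (1S,2S,4R)-4-[(2R,5S)-5-bromo-2,6,6-trimethyloxan-2-yl]-2-chloro-1-methylcyclohexan-1-ol
Conditions: trichloroisocyanuric acid, acetone/H2O, 0 °C
Reagents that add atoms: trichloroisocyanuric acid, O=C1N(Cl)C(=O)N(Cl)C(=O)N1Cl; water, O
Why: Chlorohydrin formation, in which the chloronium ion on the face trans to the ring C1 substituent should be opened by water at the tertiary carbon (Markovnikov and trans-diaxial, Fürst–Plattner rule), which sets both new ring stereocentres relative to the bought one.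

**Step 7**
Reactants: 14 (1S,2S,4R)-4-[(2R,5S)-5-bromo-2,6,6-trimethyloxan-2-yl]-2-chloro-1-methylcyclohexan-1-ol
Product: 15 (3S,6R)-3-bromo-6-[(1R,3S,4S)-4-bromo-3-chloro-4-methylcyclohexyl]-2,2,6-trimethyloxane
Conditions: Me3SiBr, CH2Cl2, −40 to 0 °C
Reagents that add atoms: bromotrimethylsilane, C[Si](C)(C)Br
Why: SN1 substitution with neighbouring-group participation, in which ionisation of the axial tertiary hydroxyl is assisted by the antiperiplanar axial chlorine and the chloronium ion is opened by bromide at the tertiary carbon, where Markovnikov and trans-diaxial preferences coincide, so that bromine should replace hydroxyl with retention.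

**Compound list**

1 | (R)-(+)-limonene, (4R)-1-methyl-4-(prop-1-en-2-yl)cyclohex-1-ene | CC(=C)[C@@H]1CCC(C)=CC1 | starting material
2 | ethylene oxide (oxirane) | C1CO1 | starting material
3 | {2-[(1R)-4-methylcyclohex-3-en-1-yl]prop-2-en-1-yl}lithium | [Li]CC(=C)[C@@H]1CCC(C)=CC1 | intermediate
4 | 4-[(1R)-4-methylcyclohex-3-en-1-yl]pent-4-en-1-ol | OCCCC(=C)[C@@H]1CCC(C)=CC1 | intermediate
5 | (4R)-4-(5-bromopent-1-en-2-yl)-1-methylcyclohex-1-ene | BrCCCC(=C)[C@@H]1CCC(C)=CC1 | intermediate
6 | menthyl 4-methylbenzenesulfinate (crystalline diastereomer, enantiopure; structures 6, 8 and 9 do not show the hand of the auxiliary) | CC1CCC(C(C1)OS(=O)c1ccc(C)cc1)C(C)C | starting material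
7 | bromo{4-[(1R)-4-methylcyclohex-3-en-1-yl]pent-4-en-1-yl}magnesium | Br[Mg]CCCC(=C)[C@@H]1CCC(C)=CC1 | intermediate
8 | 1-methyl-4-({4-[(1R)-4-methylcyclohex-3-en-1-yl]pent-4-en-1-yl}sulfinyl)benzene | Cc1ccc(cc1)S(=O)CCCC(=C)[C@@H]1CCC(C)=CC1 | intermediate
9 | 1-({(1S)-1-bromo-4-[(1R)-4-methylcyclohex-3-en-1-yl]pent-4-en-1-yl}sulfinyl)-4-methylbenzene | Cc1ccc(cc1)S(=O)[C@@H](Br)CCC(=C)[C@@H]1CCC(C)=CC1 | intermediate
10 | acetone | CC(C)=O | starting material
11 | chloro{(1S)-1-bromo-4-[(1R)-4-methylcyclohex-3-en-1-yl]pent-4-en-1-yl}magnesium | Cl[Mg][C@@H](Br)CCC(=C)[C@@H]1CCC(C)=CC1 | intermediate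
12 | (3S)-3-bromo-2-methyl-6-[(1R)-4-methylcyclohex-3-en-1-yl]hept-6-en-2-ol | CC(C)(O)[C@@H](Br)CCC(=C)[C@@H]1CCC(C)=CC1 | intermediate
13 | (3S,6R)-3-bromo-2,2,6-trimethyl-6-[(1R)-4-methylcyclohex-3-en-1-yl]oxane | CC1(C)O[C@@](C)([C@@H]2CCC(C)=CC2)CC[C@@H]1Br | intermediate
14 | (1S,2S,4R)-4-[(2R,5S)-5-bromo-2,6,6-trimethyloxan-2-yl]-2-chloro-1-methylcyclohexan-1-ol | CC1(C)O[C@@](C)([C@@H]2CC[C@](C)(O)[C@@H](Cl)C2)CC[C@@H]1Br | intermediate
15 | (3S,6R)-3-bromo-6-[(1R,3S,4S)-4-bromo-3-chloro-4-methylcyclohexyl]-2,2,6-trimethyloxane (deoxy isocaespitol) | CC1(C)O[C@@](C)([C@@H]2CC[C@](C)(Br)[C@@H](Cl)C2)CC[C@@H]1Br | target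

Total step count: 7. Longest linear sequence: 7 steps, from (R)-limonene 1.

**Steps most likely to fail**

Step 5 (key step). Several processes may go wrong:
- bromine–magnesium exchange may compete with sulfoxide–magnesium exchange;
- the carbenoid may undergo α-elimination or lose its configuration before addition;
- addition to acetone may be sluggish;
- the acid may ionise the bromohydrin or shift the ring double bond, which would scramble the cyclohexene stereocentre;
- the 1,4-relay from C3 to C6 may be weak and give the C6 epimer.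

The fallback makes the two bonds in separate, known operations and puts both oxane stereocentres under reagent or catalyst control. It sets out from alcohol 4 and comes back at 13. Carbamoylation of 4 (N,N-diisopropylcarbamoyl chloride, NaH, THF) gives 4-[(1R)-4-methylcyclohex-3-en-1-yl]pent-4-en-1-yl N,N-di(propan-2-yl)carbamate F1. Sparteine-mediated asymmetric lithiation of the O-alkyl carbamate (s-BuLi, (+)-sparteine, Et2O, −78 °C) and trapping with acetone gives (3S)-2-hydroxy-2-methyl-6-[(1R)-4-methylcyclohex-3-en-1-yl]hept-6-en-3-yl N,N-di(propan-2-yl)carbamate F2. LiAlH4 in THF removes the carbamoyl group to give (3S)-2-methyl-6-[(1R)-4-methylcyclohex-3-en-1-yl]hept-6-ene-2,3-diol F3. Selective mesylation of the secondary hydroxyl (MsCl, Et3N, CH2Cl2, −20 °C) gives (3S)-2-hydroxy-2-methyl-6-[(1R)-4-methylcyclohex-3-en-1-yl]hept-6-en-3-yl methanesulfonate F4, which K2CO3 in MeOH closes with inversion to (3R)-2,2-dimethyl-3-{3-[(1R)-4-methylcyclohex-3-en-1-yl]but-3-en-1-yl}oxirane F5. Li2NiBr4 in THF opens F5 at the secondary carbon with a second inversion and gives bromohydrin 12, now isolated. The oxane is then closed under neutral conditions and catalyst control by cobalt–salen-catalysed hydrogen-atom-transfer hydroalkoxylation, which gives 13. Its reagents are [N,N'-bis(3,5-di-tert-butylsalicylidene)-1,2-cyclohexanediaminato]cobalt in the enantiomeric form matched to the (6R) product, N-fluoro-2,4,6-trimethylpyridinium triflate and (Me2SiH)2O in PhCF3; these leave the ring alkene alone.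

Step 4. The bromination may discriminate poorly between the two faces of the sulfonium ylide (epimers at the C–Br carbon), and NBS may attack the trisubstituted ring alkene. The fallback forms the C–Br stereocentre by C–C bond formation instead of C–Br bond formation. It sets out from limonene 1 and comes back at 9. The allylic lithiation of step 1 is repeated but trapped with paraformaldehyde, which gives the lower homologue 3-[(1R)-4-methylcyclohex-3-en-1-yl]but-3-en-1-ol F6. I2, PPh3 and imidazole in CH2Cl2 convert F6 into (4R)-4-(4-iodobut-1-en-2-yl)-1-methylcyclohex-1-ene F7. Alkylation of the α-lithio derivative of bromomethyl p-tolyl sulfoxide (LDA, THF, −78 °C, then F7), using the sulfoxide enantiomer that sets the drawn C–Br configuration, gives 9 directly, the alkylation being directed by the sulfur stereocentre.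

Step 6. Ene-type allylic chlorination may take over from addition, and water may attack a weakly bridged chloronium ion from both faces, with loss of facial and trans selectivity. The fallback uses bromine as the electrophile and chloride as the nucleophile. It sets out from 13 and comes back at 14. NBS in aqueous acetone gives the trans-diaxial bromohydrin (1S,2S,4R)-2-bromo-4-[(2R,5S)-5-bromo-2,6,6-trimethyloxan-2-yl]-1-methylcyclohexan-1-ol F8. K2CO3 in MeOH closes it to the epoxide (1S,4R,6R)-4-[(2R,5S)-5-bromo-2,6,6-trimethyloxan-2-yl]-1-methyl-7-oxabicyclo[4.1.0]heptane F9, with oxygen cis to the oxanyl group. Li2CuCl4 in THF opens F9 trans-diaxially at the secondary carbon (Fürst–Plattner rule) and gives chlorohydrin 14.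

**Further compounds**

F1 | step 5 | 4-[(1R)-4-methylcyclohex-3-en-1-yl]pent-4-en-1-yl N,N-di(propan-2-yl)carbamate | CC(C)N(C(C)C)C(=O)OCCCC(=C)[C@@H]1CCC(C)=CC1
F2 | step 5 | (3S)-2-hydroxy-2-methyl-6-[(1R)-4-methylcyclohex-3-en-1-yl]hept-6-en-3-yl N,N-di(propan-2-yl)carbamate | CC(C)N(C(C)C)C(=O)O[C@@H](CCC(=C)[C@@H]1CCC(C)=CC1)C(C)(C)O
F3 | step 5 | (3S)-2-methyl-6-[(1R)-4-methylcyclohex-3-en-1-yl]hept-6-ene-2,3-diol | O[C@@H](CCC(=C)[C@@H]1CCC(C)=CC1)C(C)(C)O
F4 | step 5 | (3S)-2-hydroxy-2-methyl-6-[(1R)-4-methylcyclohex-3-en-1-yl]hept-6-en-3-yl methanesulfonate | CS(=O)(=O)O[C@@H](CCC(=C)[C@@H]1CCC(C)=CC1)C(C)(C)O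
F5 | step 5 | (3R)-2,2-dimethyl-3-{3-[(1R)-4-methylcyclohex-3-en-1-yl]but-3-en-1-yl}oxirane | CC1(C)O[C@@H]1CCC(=C)[C@@H]2CCC(C)=CC2
F6 | step 4 | 3-[(1R)-4-methylcyclohex-3-en-1-yl]but-3-en-1-ol | OCCC(=C)[C@@H]1CCC(C)=CC1
F7 | step 4 | (4R)-4-(4-iodobut-1-en-2-yl)-1-methylcyclohex-1-ene | ICCC(=C)[C@@H]1CCC(C)=CC1
F8 | step 6 | (1S,2S,4R)-2-bromo-4-[(2R,5S)-5-bromo-2,6,6-trimethyloxan-2-yl]-1-methylcyclohexan-1-ol | CC1(C)O[C@@](C)([C@@H]2CC[C@](C)(O)[C@@H](Br)C2)CC[C@@H]1Br
F9 | step 6 | (1S,4R,6R)-4-[(2R,5S)-5-bromo-2,6,6-trimethyloxan-2-yl]-1-methyl-7-oxabicyclo[4.1.0]heptane | CC1(C)O[C@@](C)([C@@H]2CC[C@]3(C)O[C@@H]3C2)CC[C@@H]1Br
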